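## Retrosynthetic overview

1. The target comes from the spiro acyl-trione diol by a final gem-diprenylation at C5, which creates no stereocentre.
2. The acyl-trione (ring A) is built last by a new lactone-selective (3+3) Claisen annulation of a bridged lactone ester with 5-methylhexane-2,4-dione. The lactone carbonyl becomes C6, and this fixes the spiro centre.
3. The bridged lactone ester comes from a cyclopentanone-tethered malonate by Mn(OAc)3 oxidative radical cyclisation–lactonisation, which closes ring B (cyclohexane) and the lactone bridge and sets C7'; methyl addition to the ketone then sets C3'.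
4. The malonate comes from a Mannich base (latent 2-methylidene ketone) and dimethyl malonate; the Mannich base comes from cyclopent-2-en-1-one, isopropenylmagnesium bromide and Eschenmoser's salt by asymmetric conjugate addition with enolate trapping.
5. Ring order: ring C (cyclopentane, present from the start), then ring B with the lactone bridge, then ring A. No protecting groups are used.

Assumption: the target is treated as the enol tautomer written in its SMILES; locants are those of spiro[cyclohexane-1,5'-indene] (C1 spiro, C2/C6 ring carbonyls, C3 acyl carbon, C5 diprenyl carbon) and of 7,5-(epoxymethano)indene for the bridged lactones.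

## Route

Step 1
Reactants: 1 cyclopent-2-en-1-one; 2 isopropenylmagnesium bromide; 3 N,N-dimethylmethylideneammonium iodide (Eschenmoser's salt)
Product: 5 (2S,3S)-2-[(dimethylamino)methyl]-3-(prop-1-en-2-yl)cyclopentan-1-one, via magnesium enolate 4 (not isolated)
Conditions: CuBr·SMe2 (5 mol %), 1-[2-(diphenylphosphino)ferrocenyl]ethyldicyclohexylphosphine (Josiphos, 6 mol %; ligand enantiomer chosen to give 3S), t-BuOMe, −78 °C; then 3, THF, −78 → 0 °C
Reagents that add atoms: none
Why: Copper-catalysed asymmetric conjugate addition of the alkenyl Grignard reagent sets C3 (S) under ligand control, and the magnesium enolate is then trapped regiospecifically at C2 by the iminium ion (Mannich reaction) anti to the new isopropenyl group, giving the 2,3-trans (2S) product.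

Step 2
Reactants: 5 (2S,3S)-2-[(dimethylamino)methyl]-3-(prop-1-en-2-yl)cyclopentan-1-one; 6 dimethyl malonate
Product: 9 dimethyl 2-{[(1R,5S)-2-oxo-5-(prop-1-en-2-yl)cyclopentyl]methyl}propanedioate, via methiodide 7 (not isolated), via enone 8 (not isolated)
Conditions: MeI (3 equiv), acetone, 25 °C, then evaporate; 6 (1.5 equiv), NaOMe (1.1 equiv), MeOH, 0 → 25 °C
Reagents that add atoms: none
Why: Quaternisation makes the Mannich base a latent enone that is unmasked by E1cB loss of trimethylamine and intercepted at once by sodium dimethyl malonate (Michael addition), the α-carbon being protonated to the thermodynamically favoured 2,3-trans cyclopentanone (descriptor R only through a priority change).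

Step 3
Reactants: 9 dimethyl 2-{[(1R,5S)-2-oxo-5-(prop-1-en-2-yl)cyclopentyl]methyl}propanedioate
Product: 10 methyl (3aR,5R,7R,7aS)-7-methyl-3,9-dioxooctahydro-1H-7,5-(epoxymethano)indene-5-carboxylate
Conditions: Mn(OAc)3·2H2O (2.2 equiv), degassed AcOH, 70 °C
Reagents that add atoms: none
Why: Mn(OAc)3-based oxidative free-radical cyclisation ending in lactonisation, in which the electrophilic malonyl radical adds 6-endo to the CH2 terminus of the 1,1-disubstituted alkene through a chair transition state with the trans cyclopentane bonds equatorial, the tertiary radical is oxidised by the second equivalent of trivalent manganese to the cation, and whichever ester is axial captures it, so the γ-lactone closes with O axial and CH3 equatorial at C7 (R) and the two carboxyl carbons on C5 become different (lactone C=O cis to the C7 oxygen).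

Step 4
Reactants: 10 methyl (3aR,5R,7R,7aS)-7-methyl-3,9-dioxooctahydro-1H-7,5-(epoxymethano)indene-5-carboxylate
Product: 11 methyl (3S,3aR,5R,7R,7aS)-3-hydroxy-3,7-dimethyl-9-oxooctahydro-1H-7,5-(epoxymethano)indene-5-carboxylate
Conditions: MeMgBr (1.5 equiv), CeCl3 (1.5 equiv), THF, −78 °C; then H2O
Reagents that add atoms: methylmagnesium bromide, C[Mg]Br
Why: Cerium-assisted Grignard 1,2-addition attacks only the ketone (lactone and hindered ester are spared at −78 °C and enolisation is suppressed) from the face carrying the adjacent angular C3a–H, the other face being screened by the axial hydrogens at C7a and C4, which gives the 3S carbinol with OH cis to C4.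

Step 5
Reactants: 11 methyl (3S,3aR,5R,7R,7aS)-3-hydroxy-3,7-dimethyl-9-oxooctahydro-1H-7,5-(epoxymethano)indene-5-carboxylate; 12 5-methylhexane-2,4-dione
Product: 14 (1S,3'S,3a'R,7'R,7a'S)-3',4,7'-trihydroxy-3',7'-dimethyl-3-(2-methylpropanoyl)-1',2',3',3a',4',6',7',7a'-octahydrospiro[cyclohex-3-ene-1,5'-indene]-2,6-dione, via triketo ester 13 (not isolated)
Conditions: 12 (3.3 equiv), LiN(i-Pr)2 (6.6 equiv), THF, −78 → 0 °C; add 11, −78 → 25 °C; quench AcOH, −78 °C (no strong acid; 14 is used promptly)
Reagents that add atoms: none
Why: Proposed new method: a lactone-selective (3+3) double Claisen annulation in which the terminal carbanion of the diketone dianion opens the strained bridged γ-lactone (far more electrophilic than the hindered methyl ester on the same carbon) to give the C7' alkoxide and triketo ester 13, whose central diketone carbon then closes ring A by 6-exo Claisen (Dieckmann-type) attack on the ester, so that the former lactone carbonyl, cis to the C7' oxygen by construction, becomes C6 and the spiro centre C1 is fixed as S; the closest known reactions are the γ-acylation of β-diketone dianions by esters and lactones and the biomimetic Claisen cyclisation of 3,5,7-triketo esters to acylphloroglucinols.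

Step 6
Reactants: 14 (1S,3'S,3a'R,7'R,7a'S)-3',4,7'-trihydroxy-3',7'-dimethyl-3-(2-methylpropanoyl)-1',2',3',3a',4',6',7',7a'-octahydrospiro[cyclohex-3-ene-1,5'-indene]-2,6-dione; 15 1-bromo-3-methylbut-2-ene (prenyl bromide)
Product: 17 (1S,3'S,3a'R,7'R,7a'S)-3',4,7'-trihydroxy-3',7'-dimethyl-5,5-bis(3-methylbut-2-en-1-yl)-3-(2-methylpropanoyl)-1',2',3',3a',4',6',7',7a'-octahydrospiro[cyclohex-3-ene-1,5'-indene]-2,6-dione (CNP0273836.6), via monoprenyl trione 16 (not isolated)
Conditions: NaOMe (3.3 equiv), MeOH, 0 °C; 15 (2.5 equiv), 0 → 25 °C; then AcOH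
Reagents that add atoms: none
Why: Twofold C-alkylation (SN2) of the trione enolate at C5, the only ring carbon that still carries hydrogen between two carbonyl groups, as in the classical gem-prenylation of acylphloroglucinols to lupulone-type β-acids, with no stereocentre created or touched.

## Compound list

1 | cyclopent-2-en-1-one | O=C1CCC=C1 | starting material
2 | isopropenylmagnesium bromide | CC(=C)[Mg]Br | starting material
3 | N,N-dimethylmethylideneammonium iodide (Eschenmoser's salt) | C=[N+](C)C.[I-] | starting material
4 | bromomagnesium (3S)-3-(prop-1-en-2-yl)cyclopent-1-en-1-olate | Br[Mg]OC1=C[C@H](CC1)C(C)=C | intermediate (not isolated)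
5 | (2S,3S)-2-[(dimethylamino)methyl]-3-(prop-1-en-2-yl)cyclopentan-1-one | CN(C)C[C@@H]1[C@H](CCC1=O)C(C)=C | intermediate
6 | dimethyl malonate | COC(=O)CC(=O)OC | starting material
7 | [(1S,5S)-2-oxo-5-(prop-1-en-2-yl)cyclopentyl]-N,N,N-trimethylmethanaminium iodide | C[N+](C)(C)C[C@@H]1[C@H](CCC1=O)C(C)=C.[I-] | intermediate (not isolated)
8 | (3R)-2-methylidene-3-(prop-1-en-2-yl)cyclopentan-1-one | C=C1[C@H](CCC1=O)C(C)=C | intermediate (not isolated)
9 | dimethyl 2-{[(1R,5S)-2-oxo-5-(prop-1-en-2-yl)cyclopentyl]methyl}propanedioate | COC(=O)C(C[C@@H]1[C@H](CCC1=O)C(C)=C)C(=O)OC | intermediate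
10 | methyl (3aR,5R,7R,7aS)-7-methyl-3,9-dioxooctahydro-1H-7,5-(epoxymethano)indene-5-carboxylate (trans-fused keto γ-lactone ester) | O=C1[C@@]2(C[C@@H]3[C@H](CCC3=O)[C@](C)(O1)C2)C(=O)OC | intermediate
11 | methyl (3S,3aR,5R,7R,7aS)-3-hydroxy-3,7-dimethyl-9-oxooctahydro-1H-7,5-(epoxymethano)indene-5-carboxylate | O=C1[C@@]2(C[C@@H]3[C@H](CC[C@]3(C)O)[C@](C)(O1)C2)C(=O)OC | intermediate
12 | 5-methylhexane-2,4-dione | CC(C)C(=O)CC(C)=O | starting material
13 | methyl (3S,3aR,5S,7R,7aS)-3,7-dihydroxy-3,7-dimethyl-5-(6-methyl-3,5-dioxoheptanoyl)octahydro-1H-indene-5-carboxylate | CC(C)C(=O)CC(=O)CC(=O)[C@@]1(C[C@@H]2[C@H](CC[C@]2(C)O)[C@](C)(O)C1)C(=O)OC | intermediate (not isolated)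
14 | (1S,3'S,3a'R,7'R,7a'S)-3',4,7'-trihydroxy-3',7'-dimethyl-3-(2-methylpropanoyl)-1',2',3',3a',4',6',7',7a'-octahydrospiro[cyclohex-3-ene-1,5'-indene]-2,6-dione | C1C(=O)[C@@]2(C[C@@H]3[C@H](CC[C@]3(C)O)[C@](C)(O)C2)C(=O)C(C(=O)C(C)C)=C1O | intermediate
15 | 1-bromo-3-methylbut-2-ene (prenyl bromide) | CC(C)=CCBr | starting material
16 | (1S,3'S,3a'R,7'R,7a'S)-3',4,7'-trihydroxy-3',7'-dimethyl-5-(3-methylbut-2-en-1-yl)-3-(2-methylpropanoyl)-octahydrospiro[cyclohex-3-ene-1,5'-indene]-2,6-dione (C5 epimers and enol tautomers) | CC(C)=CCC1C(=O)[C@@]2(C[C@@H]3[C@H](CC[C@]3(C)O)[C@](C)(O)C2)C(=O)C(C(=O)C(C)C)=C1O | intermediate (not isolated)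
17 | (1S,3'S,3a'R,7'R,7a'S)-3',4,7'-trihydroxy-3',7'-dimethyl-5,5-bis(3-methylbut-2-en-1-yl)-3-(2-methylpropanoyl)-1',2',3',3a',4',6',7',7a'-octahydrospiro[cyclohex-3-ene-1,5'-indene]-2,6-dione | CC(C)=CCC1(CC=C(C)C)C(=O)[C@@]2(C[C@@H]3[C@H](CC[C@]3(C)O)[C@](C)(O)C2)C(=O)C(C(=O)C(C)C)=C1O | target

## Step count and risks

Total steps: 6. Longest linear sequence: 6 steps (from cyclopent-2-en-1-one).

The three steps most likely to fail:

**Step 5 (the proposed new annulation).** The risks are attack of the dianion on the methyl ester instead of the lactone (which would give the C1 epimer) and O- instead of C-cyclisation of 13. The fallback uses known chemistry, sets out from 11 and comes back at 14. The lactone is first opened with Me(MeO)NH·HCl/AlMe3 (CH2Cl2, 0 → 25 °C) to give the hydroxy Weinreb amide F4, used crude. At −78 °C the Weinreb amide is the only competent acyl donor towards the dilithium dianion of 12, and its chelated tetrahedral adduct prevents over-reaction, so γ-acylation gives triketo ester 13, here isolated after an AcOH quench. Mg(OMe)2 in MeOH at 60 °C then effects the classical magnesium-templated Claisen cyclisation of the triketo ester (C- rather than O-acylation) to 14.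

**Step 1 (enantioselectivity of copper-catalysed alkenyl Grignard addition to cyclopentenone).** The fallback replaces asymmetric catalysis by classical resolution, sets out from 1 (with 2 and 3) and comes back at 5. The same conjugate addition/Mannich trapping is run with CuI (5 mol %) and no chiral ligand, giving the racemic trans Mannich base F1. One diastereomeric salt is crystallised from EtOH/EtOAc with O,O'-di-p-toluoyltartaric acid (one enantiomer, whichever gives the less soluble salt with the wanted amine) to constant rotation, giving the hydrogen tartrate salt F2. Aqueous NaHCO3 liberates 5.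

**Step 4 (facial selectivity of methyl addition at C3).** If the Grignard reagent gives mainly the 3R carbinol, the fallback sets out from 10 and comes back at 11 with the complementary order of bond formation. Wittig methylenation (Ph3PCH3Br, KOt-Bu, THF, 0 °C; the ketone reacts, lactone and ester do not) gives the methylidene lactone ester F3. Mukaiyama hydration (cobalt bis(acetylacetonate) 10 mol %, PhSiH3, O2, i-PrOH, 25 °C) then adds H to the CH2 terminus and delivers oxygen to the tertiary C3 radical from the same open face that the carbon nucleophile prefers. The hydroxyl therefore ends up where the methyl group was, which inverts the outcome at C3 and gives 11.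

## Further compounds

F1 | step 1 | racemic trans-2-[(dimethylamino)methyl]-3-(prop-1-en-2-yl)cyclopentan-1-one | CN(C)CC1C(CCC1=O)C(C)=C
F2 | step 1 | (2S,3S)-2-[(dimethylammonio)methyl]-3-(prop-1-en-2-yl)cyclopentan-1-one hydrogen 2,3-bis(4-methylbenzoyloxy)butanedioate (the structure does not show the hand of the tartrate) | C[NH+](C)C[C@@H]1[C@H](CCC1=O)C(C)=C.OC(=O)C(OC(=O)c1ccc(C)cc1)C(OC(=O)c1ccc(C)cc1)C([O-])=O
F3 | step 4 | methyl (3aR,5R,7R,7aS)-7-methyl-3-methylidene-9-oxooctahydro-1H-7,5-(epoxymethano)indene-5-carboxylate | O=C1[C@@]2(C[C@@H]3[C@H](CCC3=C)[C@](C)(O1)C2)C(=O)OC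
F4 | step 5 | methyl (3S,3aR,5S,7R,7aS)-3,7-dihydroxy-5-[methoxy(methyl)carbamoyl]-3,7-dimethyloctahydro-1H-indene-5-carboxylate | CON(C)C(=O)[C@@]1(C[C@@H]2[C@H](CC[C@]2(C)O)[C@](C)(O)C1)C(=O)OC
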